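**Plan**

- Retrosynthesis: the two O–benzyl helper bonds are cut first. Next comes the C4–C5 bond of the O-octadecyl chain (counted from the ester oxygen), which leads back to pentadecanoic acid and a 5-(acyloxy)pentanoic acid, each as its N-acyloxyphthalimide. Then the ester C(=O)–O bond is cut, which is the lactone C–O bond of 7-hydroxy-8-methoxychroman-2-one, and last the aryl–CH2 bond, to 2-methoxyresorcinol and acrylic acid.
- Enabling feature: C4 and C5 are unsubstituted CH2 groups of an unbranched chain and the ester oxygen is δ to C4, so both carbons are plain primary radicals available by decarboxylation. The 1,2,3-trioxygenated benzene ring would not survive an anodic (Kolbe) coupling, so the radicals are made and joined reductively at a cathode under nickel catalysis.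
- Forward: the only ring formed is the temporary δ-lactone (dihydrocoumarin). It fixes the 2,4-dihydroxy-3-methoxy pattern and then acts as acyl donor, being opened by tert-butyl 5-hydroxypentanoate while both phenols are benzylated.
- Acid unmasking, activation, electrochemical joining of the C4 and C14 units to the C18 chain, and hydrogenolysis follow.
- Stereochemistry (remark): the target has no stereocentre and no stereogenic double bond, so it is achiral and nothing has to be controlled. All numbered starting materials are taken to be catalogue chemicals.

Key step: step 6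

**Route**

Step 1
Reactants: 1 2-methoxybenzene-1,3-diol (2-methoxyresorcinol); 2 acrylic acid
Product: 4 7-hydroxy-8-methoxychroman-2-one, via 3-(2,4-dihydroxy-3-methoxyphenyl)propanoic acid 3 (not isolated)
Conditions: Amberlyst-15, toluene, reflux (Dean–Stark); slight excess of 1
Reagents that add atoms: none
Why: Acid-catalysed Friedel–Crafts conjugate hydroarylation of acrylic acid occurs at C4 of the resorcinol (ortho/para to the two hydroxyls and identical with C6 by symmetry), and the ortho-hydroxy acid lactonises under the dehydrating conditions, as known for resorcinol-type phenols.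

Step 2
Reactants: 4 7-hydroxy-8-methoxychroman-2-one; 5 tert-butyl 5-hydroxypentanoate
Product: 8 tert-butyl 5-({3-[2,4-bis(benzyloxy)-3-methoxyphenyl]propanoyl}oxy)pentanoate, via 7-(benzyloxy)-8-methoxychroman-2-one 6 (not isolated), via tert-butyl 5-({3-[4-(benzyloxy)-2-hydroxy-3-methoxyphenyl]propanoyl}oxy)pentanoate 7 (not isolated)
Conditions: Cs2CO3, BnBr, DMF, 4 Å MS, rt; then 5, 50 °C
Reagents that add atoms: benzyl bromide, BrCc1ccccc1
Why: Williamson benzylation of the 7-OH is followed by carbonate-mediated ring-opening transesterification of the activated aryl lactone by the primary alcohol, driven forward because the released 2-phenoxide is O-benzylated in situ (the known alcoholysis/O-alkylation of dihydrocoumarins), while the tert-butyl ester is inert.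

Step 3
Reactants: 8 tert-butyl 5-({3-[2,4-bis(benzyloxy)-3-methoxyphenyl]propanoyl}oxy)pentanoate
Product: 9 5-({3-[2,4-bis(benzyloxy)-3-methoxyphenyl]propanoyl}oxy)pentanoic acid
Conditions: 85% aq. H3PO4, toluene, rt to 40 °C
Reagents that add atoms: none
Why: Acidolysis of the tert-butyl ester by alkyl–oxygen cleavage with aqueous phosphoric acid is selective over the primary alkyl ester and the aryl benzyl ethers.

Step 4
Reactants: 9 5-({3-[2,4-bis(benzyloxy)-3-methoxyphenyl]propanoyl}oxy)pentanoic acid
Product: 10 1,3-dioxoisoindolin-2-yl 5-({3-[2,4-bis(benzyloxy)-3-methoxyphenyl]propanoyl}oxy)pentanoate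
Conditions: N-hydroxyphthalimide, DIC, DMAP (cat.), CH2Cl2, rt
Reagents that add atoms: N-hydroxyphthalimide, O=C1c2ccccc2C(=O)N1O
Why: Carbodiimide (Steglich-type) condensation with N-hydroxyphthalimide gives the bench-stable redox-active ester, and no competing acyl acceptor is present because both phenols are benzylated.

Step 5
Reactants: 11 pentadecanoic acid
Product: 12 1,3-dioxoisoindolin-2-yl pentadecanoate
Conditions: N-hydroxyphthalimide, DIC, DMAP (cat.), CH2Cl2, rt
Reagents that add atoms: N-hydroxyphthalimide, O=C1c2ccccc2C(=O)N1O
Why: The same carbodiimide condensation converts the fatty acid into its crystalline redox-active ester, the tetradecyl radical precursor.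

Step 6
Reactants: 10 1,3-dioxoisoindolin-2-yl 5-({3-[2,4-bis(benzyloxy)-3-methoxyphenyl]propanoyl}oxy)pentanoate; 12 1,3-dioxoisoindolin-2-yl pentadecanoate
Product: 13 octadecyl 3-[2,4-bis(benzyloxy)-3-methoxyphenyl]propanoate
Conditions: 12 (3 equiv), NiCl2·6H2O (20 mol%), 2,2':6',2''-terpyridine (20 mol%), AgNO3 (0.3 equiv), NMP, Mg(+)/RVC(−), undivided cell, constant current, rt
Reagents that add atoms: none
Why: Cathodically generated low-valent Ni(terpyridine) transfers an electron to each N-acyloxyphthalimide, whose radical anion fragments to phthalimide anion, CO2 and a primary alkyl radical (tetradecyl from 12, 4-(acyloxy)butyl from 10), while the magnesium anode is consumed as the terminal reductant. The two radicals are captured in turn at nickel, and C(sp3)–C(sp3) reductive elimination from the dialkylnickel species forms the C4–C5 bond of the octadecyl chain. The closest known reaction type is the nickel-electrocatalytic doubly decarboxylative cross-coupling of two primary redox-active esters, the reductive counterpart of a mixed Kolbe electrolysis. No ring is closed and no stereocentre is created. The step needs cross-coupling over homo-coupling, which is statistical between two similar primary radicals and is secured by the threefold excess of the cheap C15 ester 12, whose homodimer octacosane is a non-polar hydrocarbon that chromatography should remove. It also needs chemoselectivity, which the substrate secures because the reductive potential leaves the easily oxidised 1,2,3-trioxygenated benzene ring, the benzyl ethers and the propanoate ester untouched, and because the ester oxygen is δ to the radical carbon, so neither β-scission nor a 1,2-acyloxy shift is open to it.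

Step 7
Reactants: 13 octadecyl 3-[2,4-bis(benzyloxy)-3-methoxyphenyl]propanoate
Product: 14 octadecyl 3-(2,4-dihydroxy-3-methoxyphenyl)propanoate (target)
Conditions: H2 (1 atm), 10% Pd/C, EtOAc, rt
Reagents that add atoms: none
Why: Palladium-catalysed hydrogenolysis of the two aryl benzyl ethers leaves the alkyl ester, the methyl ether and the saturated chain untouched and frees both phenols under neutral conditions, under which the 2-hydroxyphenyl ester should not relactonise.

**Compound list**

1 | 2-methoxybenzene-1,3-diol (2-methoxyresorcinol) | COc1c(O)cccc1O | starting material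
2 | acrylic acid | C=CC(=O)O | starting material
3 | 3-(2,4-dihydroxy-3-methoxyphenyl)propanoic acid | OC(=O)CCc1ccc(O)c(OC)c1O | intermediate
4 | 7-hydroxy-8-methoxychroman-2-one | O=C1CCc2ccc(O)c(OC)c2O1 | intermediate
5 | tert-butyl 5-hydroxypentanoate | CC(C)(C)OC(=O)CCCCO | starting material
6 | 7-(benzyloxy)-8-methoxychroman-2-one | O=C1CCc2ccc(OCc3ccccc3)c(OC)c2O1 | intermediate
7 | tert-butyl 5-({3-[4-(benzyloxy)-2-hydroxy-3-methoxyphenyl]propanoyl}oxy)pentanoate | CC(C)(C)OC(=O)CCCCOC(=O)CCc1ccc(OCc2ccccc2)c(OC)c1O | intermediate
8 | tert-butyl 5-({3-[2,4-bis(benzyloxy)-3-methoxyphenyl]propanoyl}oxy)pentanoate | CC(C)(C)OC(=O)CCCCOC(=O)CCc1ccc(OCc2ccccc2)c(OC)c1OCc1ccccc1 | intermediate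
9 | 5-({3-[2,4-bis(benzyloxy)-3-methoxyphenyl]propanoyl}oxy)pentanoic acid | OC(=O)CCCCOC(=O)CCc1ccc(OCc2ccccc2)c(OC)c1OCc1ccccc1 | intermediate
10 | 1,3-dioxoisoindolin-2-yl 5-({3-[2,4-bis(benzyloxy)-3-methoxyphenyl]propanoyl}oxy)pentanoate | O=C(CCCCOC(=O)CCc1ccc(OCc2ccccc2)c(OC)c1OCc1ccccc1)ON1C(=O)c2ccccc2C1=O | intermediate
11 | pentadecanoic acid | CCCCCCCCCCCCCCC(=O)O | starting material
12 | 1,3-dioxoisoindolin-2-yl pentadecanoate | CCCCCCCCCCCCCCC(=O)ON1C(=O)c2ccccc2C1=O | intermediate
13 | octadecyl 3-[2,4-bis(benzyloxy)-3-methoxyphenyl]propanoate | CCCCCCCCCCCCCCCCCCOC(=O)CCc1ccc(OCc2ccccc2)c(OC)c1OCc1ccccc1 | intermediate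
14 | octadecyl 3-(2,4-dihydroxy-3-methoxyphenyl)propanoate | CCCCCCCCCCCCCCCCCCOC(=O)CCc1ccc(O)c(OC)c1O | target

**Summary**

Total step count: 7. Longest linear sequence: 6 (steps 1, 2, 3, 4, 6, 7); step 5 is a one-step branch.

Steps most likely to fail:

1. Step 6. The two primary radicals partition statistically, so homo-coupling of 10 and hydrodecarboxylation (reduction of the radical or alkylnickel intermediate) may consume the valuable ester before cross-coupling. The fallback replaces radical coupling by olefin metathesis and sets out from 4. Acid-catalysed alcoholysis of the lactone in excess pent-4-en-1-ol (TsOH cat., 50 °C, neutralised before concentration) should give pent-4-en-1-yl 3-(2,4-dihydroxy-3-methoxyphenyl)propanoate F1. Cross-metathesis with excess pentadec-1-ene (Grubbs second-generation catalyst, CH2Cl2, 40 °C) should then give (E)-octadec-4-en-1-yl 3-(2,4-dihydroxy-3-methoxyphenyl)propanoate F2; any Z isomer is of no consequence. Hydrogenation (H2, Pd/C, EtOAc) saturates C4=C5 and comes back to the route at 14.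

2. Step 2. Ring opening by the alcohol may lag behind hydrolytic opening by traces of water, after which the carboxylate is benzylated, or the hindered 2-phenoxide may relactonise faster than it is benzylated. The fallback sets out from 4 and separates the operations. Exhaustive opening and benzylation (powdered KOH, BnBr, DMSO) should give benzyl 3-[2,4-bis(benzyloxy)-3-methoxyphenyl]propanoate F3. Saponification (LiOH, THF/H2O, then HCl) should give 3-[2,4-bis(benzyloxy)-3-methoxyphenyl]propanoic acid F4. SN2 alkylation of its caesium carboxylate with tert-butyl 5-bromopentanoate (Cs2CO3, DMF) comes back to the route at 8.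

3. Step 1. A second alkylation at the other activated ring position and oligomerisation of acrylic acid may outrun clean mono-hydroarylation and lactonisation. The fallback sets out from 1 and builds the ring at the coumarin oxidation level. Pechmann-type condensation with ethyl propiolate (ZnCl2, dioxane, 100 °C) should give 7-hydroxy-8-methoxy-2H-chromen-2-one F5. Hydrogenation of its C3=C4 double bond (H2, Pd/C, EtOAc/AcOH) comes back to the route at 4.

**Further compounds**

F1 | step 6 | pent-4-en-1-yl 3-(2,4-dihydroxy-3-methoxyphenyl)propanoate | C=CCCCOC(=O)CCc1ccc(O)c(OC)c1O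
F2 | step 6 | (E)-octadec-4-en-1-yl 3-(2,4-dihydroxy-3-methoxyphenyl)propanoate | CCCCCCCCCCCCC/C=C/CCCOC(=O)CCc1ccc(O)c(OC)c1O
F3 | step 2 | benzyl 3-[2,4-bis(benzyloxy)-3-methoxyphenyl]propanoate | O=C(OCc1ccccc1)CCc1ccc(OCc2ccccc2)c(OC)c1OCc1ccccc1
F4 | step 2 | 3-[2,4-bis(benzyloxy)-3-methoxyphenyl]propanoic acid | OC(=O)CCc1ccc(OCc2ccccc2)c(OC)c1OCc1ccccc1
F5 | step 1 | 7-hydroxy-8-methoxy-2H-chromen-2-one | O=c1ccc2ccc(O)c(OC)c2o1
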